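**Plan**

1. Ring numbering: O1, C2 (bears the 4-hydroxy-3-methoxyphenyl group), C3 (bears C9H2OH), C4 (bears the veratryl CH2, C7′), C5. The retrosynthesis re-protects the phenol as a benzyl ether, cuts O1–C2 (benzylic cation plus C5–OH), then C2–C3 and C4–C7′.
2. Enabling feature: with O1–C2 opened, C2 is an aryl carbonyl carbon that has to attack C3 as a nucleophile. C9–C3–C4–C5 is a four-carbon chain oxygenated at both ends, so C3 and C4 are the β- and α-carbons of a butenolide (C9 = acetal carbon, C5 = lactone carbonyl).
3. Forward: the lithiated dithiane of O-benzylvanillin adds to C3 of (5R)-5-(l-menthyloxy)furan-2(5H)-one and the enolate is benzylated at C4 by veratryl bromide. The lactone is only a template and no ring closes there.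
4. LiAlH4 opens the template (C5 and C9 become CH2OH, menthol leaves), the dithiane is hydrolysed and the ketone reduced. The tetrahydrofuran, the only ring made, arises last by C5–OH capture of the C2 benzylic cation, and hydrogenolysis frees the phenol.
5. Stereochemistry: the acetal centre, fixed by crystallisation of the l-menthyl acetal, directs C3 (anti addition) and C3 directs C4 (trans alkylation). The trans lactone becomes the 3,4-cis ring because C3 closes through its other arm, and C2 (S) follows from the 2,3-trans preference of the reversible cation closure.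

Key step: step 6

Remark: the two carbinol epimers of 16 are assumed to converge in step 10 through one benzylic cation, so 16 is carried on as a mixture at that centre only. Compound 5 is racemic and configurationally labile, and 15 is drawn in its open form although it may equilibrate with its five-membered hemiketal.

**Route**

Step 1
Reactants: 1 vanillin
Product: 2 4-benzyloxy-3-methoxybenzaldehyde
Conditions: BnBr, K2CO3, DMF, rt
Reagents that add atoms: benzyl bromide, BrCc1ccccc1
Why: Williamson etherification of the phenoxide, the only acidic site, should give the aryl benzyl ether, which tolerates the organolithium, hydride, mercury(II) and acid steps and is removable at the end by hydrogenolysis.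

Step 2
Reactants: 2 4-benzyloxy-3-methoxybenzaldehyde
Product: 3 2-(4-benzyloxy-3-methoxyphenyl)-1,3-dithiane
Conditions: HS(CH2)3SH, BF3·OEt2 (cat.), CH2Cl2, 0 °C → rt
Reagents that add atoms: propane-1,3-dithiol, SCCCS
Why: Lewis-acid-catalysed dithioacetalisation of an aromatic aldehyde is routine and turns the formyl carbon into a lithiable acyl-anion equivalent (Corey–Seebach umpolung).

Step 3
Reactants: 4 furfural
Product: 5 5-hydroxyfuran-2(5H)-one (racemic)
Conditions: O2, hν (visible), rose bengal (cat.), MeOH, 20 °C
Reagents that add atoms: oxygen, O=O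
Why: Dye-sensitised singlet oxygen adds [4+2] across the furan and the endoperoxide fragments in methanol with loss of the formyl carbon as methyl formate, the standard entry to this hydroxybutenolide.

Step 4
Reactants: 5 5-hydroxyfuran-2(5H)-one; 6 (−)-menthol
Product: 8 (5R)-5-(l-menthyloxy)furan-2(5H)-one, via 5S-epimeric menthyl acetal 7 (not isolated)
Conditions: CSA (cat.), toluene, reflux (Dean–Stark); crystallisation from petroleum ether, −20 °C; liquors re-equilibrated with CSA (cat.) and recrystallised
Reagents that add atoms: none
Why: Acid-catalysed acetalisation through the ring oxocarbenium ion should give both C5 epimers, which interconvert under the acid, and since the 5R acetal of l-menthol is the epimer that crystallises, crystallisation with re-equilibration of the liquors (crystallisation-induced diastereomer transformation) fixes the acetal centre as R.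

Step 5
Reactants: 9 3,4-dimethoxybenzyl alcohol
Product: 10 3,4-dimethoxybenzyl bromide
Conditions: PBr3, Et2O, 0 °C; used at once
Reagents that add atoms: phosphorus tribromide, BrP(Br)Br
Why: PBr3 converts the primary benzylic alcohol into the bromide by SN2 displacement of the phosphite ester, and the electron-rich, labile bromide is used directly without purification.

Step 6
Reactants: 3 2-(4-benzyloxy-3-methoxyphenyl)-1,3-dithiane; 8 (5R)-5-(l-menthyloxy)furan-2(5H)-one; 10 3,4-dimethoxybenzyl bromide
Product: 13 (3R,4R,5R)-4-[2-(4-benzyloxy-3-methoxyphenyl)-1,3-dithian-2-yl]-3-(3,4-dimethoxybenzyl)-5-(l-menthyloxy)dihydrofuran-2(3H)-one, via 2-lithio-1,3-dithiane 11 (not isolated), via lithium lactone enolate 12 (not isolated)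
Conditions: 3, n-BuLi, THF, −78 → −20 °C; 8, THF, −78 °C; then 10, DMPU, −78 → −20 °C; aq NH4Cl
Reagents that add atoms: n-butyllithium, [Li]CCCC (supplies only the lithium of 11 and 12; no atom of it remains in 13)
Why: n-BuLi deprotonates the dithiane C–H to give the sulfur- and aryl-stabilised carbanion 11 (Corey–Seebach acyl-anion equivalent), which undergoes Michael addition to the β-carbon of 8 to give lithium enolate 12, and 12 is C-alkylated by the benzylic bromide 10 in an SN2 reaction. The closest known reaction type is the tandem conjugate addition–enolate alkylation of lithiated 2-aryl-1,3-dithianes on 5-alkoxyfuran-2(5H)-ones. No ring is closed: the lactone ring is carried through unchanged and both new bonds (C2–C3 and C4–C7′ in target numbering) are exocyclic to it. The centre at the lactone β-carbon (target C3) is controlled by the 5R acetal centre, whose menthyloxy group blocks one face of the flat butenolide so that the bulky anion enters anti to it. The centre at the α-carbon (target C4) is controlled by the newly attached dithianyl group, which shields its own face of the planar enolate and forces benzylation trans, giving the (3R,4R,5R) trans,trans lactone. The step needs 1,4- over 1,2-addition and C-alkylation before retro-Michael or proton transfer: the soft, hindered, delocalised anion and the unhindered enoate secure the former, while the enolate cannot β-eliminate (its acetal oxygens sit on the γ-carbon) and DMPU with a reactive benzylic bromide makes the alkylation fast at low temperature.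

Step 7
Reactants: 13 trans,trans dithianyl menthyloxy lactone
Product: 14 (2R,3R)-2-[2-(4-benzyloxy-3-methoxyphenyl)-1,3-dithian-2-yl]-3-(3,4-dimethoxybenzyl)butane-1,4-diol
Conditions: LiAlH4, THF, 0 °C → rt; aq NaOH work-up
Reagents that add atoms: none
Why: Hydride reduction of the acylal lactone opens the ring to a hemiacetal alkoxide that expels menthoxide, and the resulting aldehyde is reduced immediately, so the carbonyl and acetal carbons become the C5 and C9 hydroxymethyl groups while the dithiane, the ethers and both stereocentres are untouched (LiAlH4 lactone reduction).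

Step 8
Reactants: 14 dithianyl diol
Product: 15 (2R,3R)-1-(4-benzyloxy-3-methoxyphenyl)-3-(3,4-dimethoxybenzyl)-4-hydroxy-2-(hydroxymethyl)butan-1-one
Conditions: HgO (red), BF3·OEt2, THF/H2O (85:15), rt
Reagents that add atoms: water, O
Why: Mercury(II)-assisted hydrolysis of the dithioacetal under non-basic conditions should unmask the aryl ketone without enolising the α-centre C3 or eliminating the β-hydroxyl.

Step 9
Reactants: 15 hydroxy ketone
Product: 16 (2R,3R)-2-[(4-benzyloxy-3-methoxyphenyl)(hydroxy)methyl]-3-(3,4-dimethoxybenzyl)butane-1,4-diol (both carbinol epimers)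
Conditions: NaBH4, MeOH/THF, 0 °C
Reagents that add atoms: none
Why: Borohydride reduction of the aryl ketone (through its open form) gives the benzylic alcohol as a mixture of epimers, which does not matter because this centre is ionised in the next step.

Step 10
Reactants: 16 triol
Product: 17 [(2S,3R,4R)-2-(4-benzyloxy-3-methoxyphenyl)-4-(3,4-dimethoxybenzyl)tetrahydrofuran-3-yl]methanol
Conditions: CSA (cat.), CH2Cl2, 0 °C → rt; quenched as soon as 16 is consumed
Reagents that add atoms: none
Why: Acid ionises the electron-rich benzylic alcohol (either epimer) to a p-alkoxybenzyl cation that the C5 hydroxyl captures in a 5-exo SN1 cycloetherification (the C9 hydroxyl could only form an oxetane), and since the closure is reversible and the all-cis alternative is strongly disfavoured, the aryl group should settle trans to the C3 hydroxymethyl, setting C2 as S.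

Step 11
Reactants: 17 O-benzyl tetrahydrofuran
Product: 18 4'-O-methyllariciresinol, [(2S,3R,4R)-4-(3,4-dimethoxybenzyl)-2-(4-hydroxy-3-methoxyphenyl)tetrahydrofuran-3-yl]methanol
Conditions: H2 (1 atm), 10% Pd/C, EtOAc, rt; stopped after one equivalent of H2
Reagents that add atoms: none
Why: Hydrogenolysis of an aryl benzyl ether over Pd/C at one atmosphere in a neutral solvent is much faster than cleavage of the benzylic C2–O1 bond of the tetrahydrofuran, so the phenol should be released without affecting the three stereocentres.

**Compound list**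

1 | vanillin | COc1cc(C=O)ccc1O | starting material
2 | 4-benzyloxy-3-methoxybenzaldehyde | COc1cc(C=O)ccc1OCc1ccccc1 | intermediate
3 | 2-(4-benzyloxy-3-methoxyphenyl)-1,3-dithiane | COc1cc(C2SCCCS2)ccc1OCc1ccccc1 | intermediate
4 | furfural | O=Cc1ccco1 | starting material
5 | 5-hydroxyfuran-2(5H)-one (racemic) | O=C1C=CC(O)O1 | intermediate
6 | (−)-menthol, (1R,2S,5R) | CC(C)[C@@H]1CC[C@@H](C)C[C@H]1O | starting material
7 | (5S)-5-(l-menthyloxy)furan-2(5H)-one | O=C1C=C[C@@H](O[C@@H]2C[C@H](C)CC[C@H]2C(C)C)O1 | intermediate
8 | (5R)-5-(l-menthyloxy)furan-2(5H)-one | O=C1C=C[C@H](O[C@@H]2C[C@H](C)CC[C@H]2C(C)C)O1 | intermediate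
9 | 3,4-dimethoxybenzyl alcohol | COc1ccc(CO)cc1OC | starting material
10 | 3,4-dimethoxybenzyl bromide | COc1ccc(CBr)cc1OC | intermediate
11 | 2-(4-benzyloxy-3-methoxyphenyl)-2-lithio-1,3-dithiane | COc1cc(C2([Li])SCCCS2)ccc1OCc1ccccc1 | intermediate
12 | lithium (4R,5R)-4-[2-(4-benzyloxy-3-methoxyphenyl)-1,3-dithian-2-yl]-5-(l-menthyloxy)-4,5-dihydrofuran-2-olate | COc1cc(C2(SCCCS2)[C@@H]2C=C(O[Li])O[C@H]2O[C@@H]2C[C@H](C)CC[C@H]2C(C)C)ccc1OCc1ccccc1 | intermediate
13 | (3R,4R,5R)-4-[2-(4-benzyloxy-3-methoxyphenyl)-1,3-dithian-2-yl]-3-(3,4-dimethoxybenzyl)-5-(l-menthyloxy)dihydrofuran-2(3H)-one | COc1cc(C2(SCCCS2)[C@@H]2[C@@H](Cc3ccc(OC)c(OC)c3)C(=O)O[C@H]2O[C@@H]2C[C@H](C)CC[C@H]2C(C)C)ccc1OCc1ccccc1 | intermediate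
14 | (2R,3R)-2-[2-(4-benzyloxy-3-methoxyphenyl)-1,3-dithian-2-yl]-3-(3,4-dimethoxybenzyl)butane-1,4-diol | COc1cc(C2(SCCCS2)[C@@H](CO)[C@H](CO)Cc2ccc(OC)c(OC)c2)ccc1OCc1ccccc1 | intermediate
15 | (2R,3R)-1-(4-benzyloxy-3-methoxyphenyl)-3-(3,4-dimethoxybenzyl)-4-hydroxy-2-(hydroxymethyl)butan-1-one | COc1cc(C(=O)[C@@H](CO)[C@H](CO)Cc2ccc(OC)c(OC)c2)ccc1OCc1ccccc1 | intermediate
16 | (2R,3R)-2-[(4-benzyloxy-3-methoxyphenyl)(hydroxy)methyl]-3-(3,4-dimethoxybenzyl)butane-1,4-diol, carbinol epimers | COc1cc(C(O)[C@@H](CO)[C@H](CO)Cc2ccc(OC)c(OC)c2)ccc1OCc1ccccc1 | intermediate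
17 | [(2S,3R,4R)-2-(4-benzyloxy-3-methoxyphenyl)-4-(3,4-dimethoxybenzyl)tetrahydrofuran-3-yl]methanol | COc1cc([C@H]2OC[C@H](Cc3ccc(OC)c(OC)c3)[C@@H]2CO)ccc1OCc1ccccc1 | intermediate
18 | 4'-O-methyllariciresinol | COc1cc([C@H]2OC[C@H](Cc3ccc(OC)c(OC)c3)[C@@H]2CO)ccc1O | target

**Summary**

Total step count: 11.
Longest linear sequence: 8 steps (steps 1, 2, 6–11 from vanillin; equally steps 3, 4, 6–11 from furfural).

**Steps most likely to fail**

Step 6. The lithiated dithiane may add 1,2 to the lactone carbonyl, or the enolate may be trapped too slowly, so that proton transfer, retro-Michael reaction on warming or over-alkylation erode the three-component coupling. The fallback separates the two bond formations. Setting out from 3 and 8, the anion of 3 is added to 8 at −78 °C and the enolate is quenched with aqueous NH4Cl. This gives the isolable Michael adduct (4R,5R)-4-[2-(4-benzyloxy-3-methoxyphenyl)-1,3-dithian-2-yl]-5-(l-menthyloxy)dihydrofuran-2(3H)-one F1. After purification, F1 is re-enolised with LDA in THF at −78 °C and alkylated with 10 in the presence of DMPU. The C4 substituent again directs the benzyl group trans, and the route is rejoined at 13.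

Step 8. With the diol free, unmasking the ketone creates a β-hydroxy ketone. Enolisation can scramble C3, water can be lost by β-elimination or by dehydration of the cyclic hemiketal to a dihydrofuran, and mercury binding to the diol can stall the hydrolysis. The fallback unmasks the ketone before the lactone is opened. Setting out from 13, the same HgO/BF3·OEt2 hydrolysis gives (3R,4R,5R)-4-(4-benzyloxy-3-methoxybenzoyl)-3-(3,4-dimethoxybenzyl)-5-(l-menthyloxy)dihydrofuran-2(3H)-one F2. In F2 the β-oxygen is locked in the acylal and the α-centre sits trans to both neighbours, its thermodynamically preferred arrangement. Adding F2 to excess LiAlH4 in THF at −78 °C and warming to rt then reduces ketone, lactone and acetal in one operation, with the ketone expected to react first. The route is rejoined at 16, one step shorter.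

Step 10. The benzylic cation may be captured by the electron-rich dimethoxyphenyl ring (six-membered Friedel–Crafts closure to an aryltetralin) instead of by the C5 hydroxyl, or the ether may isomerise under prolonged acid, lowering the 2,3-trans purity. The fallback replaces the cation closure by a quinone-methide closure on the free phenol. Setting out from 15, hydrogenolysis (H2, Pd/C, EtOAc) of the benzyl ether gives (2R,3R)-3-(3,4-dimethoxybenzyl)-4-hydroxy-1-(4-hydroxy-3-methoxyphenyl)-2-(hydroxymethyl)butan-1-one F3. NaBH4 in MeOH then gives (2R,3R)-2-(3,4-dimethoxybenzyl)-3-[hydroxy(4-hydroxy-3-methoxyphenyl)methyl]butane-1,4-diol F4. Brief treatment of F4 with dilute acid (or gentle warming in buffered aqueous medium) generates the neutral p-quinone methide. The C5 hydroxyl adds to it reversibly (oxa-1,6-addition) to give the trans tetrahydrofuran, under conditions too mild for arene attack. This rejoins the route at 18 and removes the late hydrogenolysis next to the benzylic ring ether.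

**Further compounds**

F1 | step 6 | (4R,5R)-4-[2-(4-benzyloxy-3-methoxyphenyl)-1,3-dithian-2-yl]-5-(l-menthyloxy)dihydrofuran-2(3H)-one | COc1cc(C2(SCCCS2)[C@@H]2CC(=O)O[C@H]2O[C@@H]2C[C@H](C)CC[C@H]2C(C)C)ccc1OCc1ccccc1
F2 | step 8 | (3R,4R,5R)-4-(4-benzyloxy-3-methoxybenzoyl)-3-(3,4-dimethoxybenzyl)-5-(l-menthyloxy)dihydrofuran-2(3H)-one | COc1cc(C(=O)[C@@H]2[C@@H](Cc3ccc(OC)c(OC)c3)C(=O)O[C@H]2O[C@@H]2C[C@H](C)CC[C@H]2C(C)C)ccc1OCc1ccccc1
F3 | step 10 | (2R,3R)-3-(3,4-dimethoxybenzyl)-4-hydroxy-1-(4-hydroxy-3-methoxyphenyl)-2-(hydroxymethyl)butan-1-one | COc1cc(C(=O)[C@@H](CO)[C@H](CO)Cc2ccc(OC)c(OC)c2)ccc1O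
F4 | step 10 | (2R,3R)-2-(3,4-dimethoxybenzyl)-3-[hydroxy(4-hydroxy-3-methoxyphenyl)methyl]butane-1,4-diol | COc1cc(C(O)[C@@H](CO)[C@H](CO)Cc2ccc(OC)c(OC)c2)ccc1O
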